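The readings were generated by integration for substances that don't exist, noise included.

**Slow making.** Target is made slowly and lost as it is made: after 120 s the summer run has turned 46.5% of the starting material into target and over-reaction product, yet target stands at 12.6%.

all flasks: added ligand 26 µM
- summer: starting material 23 mM; second substrate 46 mM; free enzyme 6.9 µM; run made earlier
- dusk: starting material 23 mM; second substrate 64 mM; free enzyme 6.9 µM; run made earlier
- dawn: starting material 23 mM; second substrate 100 mM; free enzyme 6.9 µM; run made earlier
- noon: starting material 23 mM; second substrate 46 mM; free enzyme 3.5 µM; run made earlier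
- amber: starting material 23 mM; second substrate 46.0 mM; free enzyme 6.9 µM; everything together at the start; time 2.0 min
- ochre: starting material 23 mM (fed, over 80 s); second substrate 46.0 mM; free enzyme 6.9 µM; all else is in the flask from the start; the feed brings no volume worth counting; time 2.0 min
- red: starting material 23 mM; second substrate 46.0 mM (fed, over 80 s); free enzyme 6.9 µM; all else is in the flask from the start; the feed brings no volume worth counting; time 2.0 min

| run | time / s | target / % | over-reaction product / % |
|---|---|---|---|
| summer | 30.0 | 8.2 | 4.7 |
| summer | 60.0 | 11.5 | 14.9 |
| summer | 90.0 | 12.0 | 25.6 |
| summer | 120 | 12.6 | 33.9 |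
| dusk | 10.0 | 3.3 | 1.4 |
| dusk | 12.0 | 4.1 | 1.9 |
| dusk | 30.0 | 6.6 | 6.9 |
| dusk | 80.0 | 8.7 | 25.6 |
| dawn | 20.0 | 4.6 | 4.6 |
| dawn | 40.0 | 5.6 | 13.0 |
| dawn | 50.0 | 5.4 | 17.1 |
| dawn | 80.0 | 5.3 | 28.1 |
| noon | 20.0 | 3.7 | 1.8 |
| noon | 40.0 | 4.8 | 4.5 |
| noon | 50.0 | 4.7 | 5.7 |
| noon | 80.0 | 5.0 | 11.0 |

(each reading ± 0.5 percentage points)



- the best flask by share of target in target plus over-reaction product; "all alike" if 1.5 percentage points covers them all (amber / ochre / red / all alike)
- share of target in target plus over-reaction product at the end, amber
- share of target in target plus over-reaction product at the end, ochre
- share of target in target plus over-reaction product at the end, red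

**Target lifetime.** Between 60.0 s and 120 s the summer run gains 19 percentage points of over-reaction product beside about 12.0% of target. That reads as 37.9 s for the target lifetime, target on hand divided by the growth rate of over-reaction product, a pseudo-first-order lifetime.

**Second substrate.** By hand, more c(second substrate) should shorten this lifetime and leave conversion alone. The dawn run reads 14.3 s, shorter than in summer. Its conversion at 80.0 s is 33.4%, against 34.3% in the dusk run.

**Free enzyme.** By hand, less enzyme should slow the making. The noon run, with about half the enzyme of the dusk run and also less second substrate (46 mM against 64 mM), converts about half as much by 80.0 s.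

**Time.** Steady making over a span T, with a fixed lifetime τ, gives a share of (τ/T)(1 − e^(−T/τ)). For amber, the summer recipe, that is 30.2%, while the summer readings give 27.1%.

**The feeds.** In the summer run the last 30.0 s convert 8.9 points, against 13 points in the first 30.0 s, and I take this as the making following c(starting material). Feeding starting material in ochre then moves the making later, which I count as a span of about 80.0 s, and that gives 41.6%, or 37.3% when scaled as the summer reading scales the rule. Feeding second substrate in red stretches the lifetime during the feed, but the 40.0 s after it are about one lifetime. So I put red between amber and ochre.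

**The forecast.** The forecast differs from my reckoning: it gives amber 27%, ochre 27.5% and red 32%, names red as best, and holds ochre close to amber on the ground that “step one is zero order in starting material”.

**The result.** Amber ends at 27.0%, ochre at 34.0% and red at 30.1%, so the best flask is ochre.

    starting material + free enzyme ⇌ first complex (K = 26.0 /M, k = 8.70 × 10⁵ /M/s)
    first complex ⇌ loaded enzyme + first product (K = 0.160 M, k = 340 /s)
    second substrate + loaded enzyme ⇌ second complex (K = 1100 /M, k = 6.90 × 10⁵ /M/s)
    second complex → free enzyme + target (k = 120 /s)
    free enzyme + added ligand ⇌ idle complex, settled at all times (K = 4.30 × 10⁵ /M)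
    second substrate + target → over-reaction product (k = 0.820 /M/s)

In ochre, half of the first step's turnover up to the end was done by 1.26 min, so the median turnover was 44.5 s old at the end, or 1.17 target lifetimes. For ochre with 12 mM of second substrate, scaling by c(second substrate) puts the lifetime at 145 s, longer than the span. The rule then gives 76.9%, and that flask ends at 80.3%.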